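## Analysis of the target

The target 21 is a twelve-carbon chain, numbered C1 (ethyl CH3) to C12 (ketone carbon). C12 is bonded to C3' of the only ring, a (6'R)-4-hydroxy-6-methyl-5,6-dihydro-2H-pyran-2-one (ring atoms O1', C2' to C6'). C5 carries the free carboxylic acid and lies inside a cross-conjugated diene: the trisubstituted C4=C5 bond (E, with C3 cis to C6) and the disubstituted C6=C7 bond (E). There are three stereocentres, C3 (S), C9 (R) and C6' (R). They are five or more atoms apart, so none can steer another and each has to be brought in separately.

The sensitive points are these. H–C3 is allylic and γ to the C5 carboxyl, so a strong base can epimerise C3 or move the C4=C5 bond. The 2-carboxy diene is a Michael acceptor and a latent Diels–Alder partner, although the cis relation of C3 and C6 keeps it out of the s-cis conformation. The acylpyranone is an acidic, chelating tricarbonyl whose C6'–O1' bond is β to the C4' carbonyl and can be opened by elimination.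

The difficulty is threefold: fixing both alkene geometries, joining the sp2 carbon C7 to the unactivated methylene C8 without base, and keeping the C5 and C12 carboxyl carbons distinguishable to the end. The strategy rests on one feature. C8 is a CH2 between C7 and the methyl-bearing C9, and C8–C12 is the C2–C6 skeleton of (R)-3-methyladipic acid. C8 can therefore be the radical left when the C1 carboxyl of a 3-methyladipic half-ester is lost, and that half-ester is the cleavage product of (R)-citronellic acid.

## Retrosynthetic reasoning

**21 to 20.** The C5 acid is released last, from tert-butyl ester 20. A tert-butyl ester survives hydroxide, the electrolysis, the thermolysis and the ring closure, and its acidolysis does not disturb the acidic tricarbonyl or the stereocentres.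

**20 to 14, 15 and 17.** The ring is taken apart at the C3'–C4' bond (Dieckmann closure of β-keto ester 19), then at the ester C–O bond of 19 (capture of acylketene 18 by alcohol 17), then at the C12–C3' bond (acylation of Meldrum's acid 15 by acid 14, giving 16). These cuts are chosen because they build the chelating tricarbonyl only at the end and bring in C6' with the purchased alcohol 17. The forward sequence has to acylate a secondary alcohol under neutral conditions and close the ring with no more than one equivalent of base.

**14 to 13.** C12 travels as a methyl ester beside the tert-butyl ester at C5. The forward reaction is a selective saponification; this is what keeps the two carboxyl carbons apart.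

**13 to 4 and 12 (C7–C8).** This cut separates the part that holds all the alkene geometry (C1–C7) from the saturated part (C8–C12). Each half then has one stereocentre from the chiral pool and can be made in few steps. A cut at C6=C7 would leave an olefination on a 2-alkylidene ester with two geometries open; a cut at C5–C6 would leave a vinyl–vinyl coupling on the finished chain. Neither shortens the fragments. The forward reaction must join a primary sp3 carbon to an alkenyl carbon without base and with retention of the C6=C7 geometry.

**4 to 1.** Redox-active ester 4 comes from half-ester 3 by esterification. Acid 3 comes from (R)-citronellic acid 1 by oxidative cleavage of its trisubstituted alkene to a methyl ester, via aldehyde 2. The two ends of 3 differ by origin (acid from 1, ester from the alkene), so no desymmetrisation is needed, and C9 is already present in 1.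

**12 to 9 and 10.** The C7–Br bond is traced to the C7–Sn bond of 11. The C5–C6 bond of 11 is cut into iodoenoate 9 and the two-carbon distannane 10 (Stille coupling). This puts the whole question of the C4=C5 geometry into 9, before the diene exists.

**9 to 7 and 5.** The C4=C5 bond of 9 is cut by a Wittig disconnection into aldehyde 8, made in the flask from alcohol 7, and iodo ylide 6, made from commercial ylide 5. C3 comes with 7.

## Alternatives that were turned down

**Alternative 1:** The disconnection lies inside a carbocycle. 4-Methylcyclohexanone A1 would be desymmetrised by an R-selective Baeyer–Villiger monooxygenase, which inserts oxygen between the carbonyl carbon (later C12) and one of the two enantiotopic α-carbons (later C7). The product is (R)-5-methyloxepan-2-one A2, with C9 set.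
- For it: C9 is made catalytically from an achiral bulk ketone in one operation, and C7 and C12 leave the lactone already differentiated as alcohol and ester. On atom economy and independence from terpene feedstock it is stronger than the chosen route.
- Against it: the two migrating carbons differ only in their relation to a remote methyl group, so a chemical peracid cannot distinguish them. Everything depends on having an enzyme of the right sense with cofactor recycling.
- Against it: A2 supplies only C7–C12. After ring opening and oxidation it gives methyl (4R)-4-methyl-6-oxohexanoate A3. The diene would then have to be finished by a C6=C7 olefination with an allylic phosphorus reagent on a 2-alkylidene ester, where α/γ regiochemistry and both geometries are open. Otherwise A3 would be oxidised to acid 3, and the route would join the chosen one after three to four steps instead of one.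
- Comparison: the chosen strategy takes the same unit, with C9, from 1 in a single cleavage and spends its risk on the bond that joins the halves.

**Alternative 2:** The disconnection is C10–C11. The dianion of (6R)-3-acetyl-4-hydroxy-6-methyl-5,6-dihydro-2H-pyran-2-one A4 (enolate plus acetyl CH2 carbanion) would be alkylated by the primary iodide tert-butyl (2E,4S)-2-[(1E,4S)-5-iodo-4-methylpent-1-en-1-yl]-4-methylhex-2-enoate A5. The product is the tert-butyl ester of the target, A6, which is the same compound as 20.
- For it: it is more convergent at the end than the chosen route. The heterocycle is made once on a small scale, and only the final deprotection follows the union, so the three steps 9–11 on the full chain are avoided.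
- Against it: the second deprotonation must choose the acetyl methyl over the ring methylene C5', and a carbanion at C5' can expel O1' and open the ring.
- Against it: the electrophile is a β-branched primary iodide, slow in SN2 and open to elimination.
- Against it: two or more equivalents of a strong amide base would act in the presence of the dienoate, whose H–C3 is vinylogously acidic and whose C4 is a Michael position.
- Against it: A5 still contains C6=C7–C8–C9, so the sp2–sp3 assembly that the chosen key step solves is only moved into the preparation of A5.
- Comparison: the chosen strategy forms the corresponding bond under neutral, base-free conditions and leaves the base-sensitive tricarbonyl to the end.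

**Alternative 3:** The disconnection is C8–C9, by sigmatropy. The propanoate tert-butyl (2E,4S)-4-methyl-2-[(1S)-1-(propanoyloxy)prop-2-en-1-yl]hex-2-enoate A7, an ester of the bis-allylic C6 carbinol, would be turned into its silyl ketene acetal. Ireland–Claisen rearrangement through a chair would form C8–C9, the (E)-C6=C7 bond and C9, giving (2S,4E,6E,8S)-6-(tert-butoxycarbonyl)-2,8-dimethyldeca-4,6-dienoic acid A8.
- For it: one pericyclic step creates a C–C bond, an alkene geometry and a stereocentre with a predictable transition state and without tin or a transition metal. In that respect it is more elegant than the chosen route.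
- Against it: C9 is then only as good as the enantiopurity of the C6 carbinol and the geometry of the ketene acetal, both of which have to be made. In the chosen route C9 is bought.
- Against it: the carbinol is allylic on both sides, so the rearrangement can also run through the C4=C5 bond, and such doubly activated esters ionise easily.
- Against it: A8 has C9 α to a carboxyl, where it can epimerise, and ends at C10. C11 and C12 must still be added by a two-carbon homologation in the presence of the diene, which costs several steps that the chosen route does not need.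
- Comparison: the chosen strategy creates no stereocentre at all in its key step and delivers the whole C8–C12 unit at the correct oxidation level.

Key step: step 7

## Route

Assumption: the acylpyranone is written as the 4-hydroxy tautomer used for the target; 20 and 21 (and the enol 16) are single compounds that exist as mixtures of enol and keto tautomers.

Step 1
Reactants: 1 (R)-citronellic acid [(3R)-3,7-dimethyloct-6-enoic acid]
Product: 3 (3R)-6-methoxy-3-methyl-6-oxohexanoic acid, via (3R)-3-methyl-6-oxohexanoic acid 2 (not isolated)
Conditions: O3, NaOH (6 equiv), MeOH/CH2Cl2 (1:4), −78 °C; then cold aq. HCl to pH 3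
Reagents that add atoms: ozone, [O-][O+]=O; methanol, CO
Why: Ozonolysis in methanolic sodium hydroxide cleaves the trisubstituted alkene; the aldehyde 2 (present as its sodium salt) is trapped as the methyl hemiacetal and oxidised on to the methyl ester. The C1 carboxylate is inert to ozone and methoxide, so the two termini emerge differentiated, and the stereocentre is not involved.

Step 2
Reactants: 3 (3R)-6-methoxy-3-methyl-6-oxohexanoic acid
Product: 4 1-(1,3-dioxoisoindolin-2-yl) 6-methyl (3R)-3-methylhexanedioate
Conditions: N-hydroxyphthalimide, DIC, DMAP (cat.), CH2Cl2, 0 °C → rt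
Reagents that add atoms: N-hydroxyphthalimide, O=C1c2ccccc2C(=O)N1O
Why: Carbodiimide (Steglich-type) esterification of a primary-alkyl carboxylic acid gives the redox-active ester; the stereocentre is β to the carboxyl and cannot epimerise.

Step 3
Reactants: 5 tert-butyl 2-(triphenylphosphoranylidene)acetate
Product: 6 tert-butyl 2-iodo-2-(triphenylphosphoranylidene)acetate
Conditions: I2, K2CO3, MeOH, 0 °C → rt, dark
Reagents that add atoms: iodine, I-I
Why: Electrophilic iodination of the stabilised ylide at carbon gives an iodophosphonium salt, which carbonate deprotonates to the isolable α-iodo ylide.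

Step 4
Reactants: 7 (S)-2-methylbutan-1-ol; 6 tert-butyl 2-iodo-2-(triphenylphosphoranylidene)acetate
Product: 9 tert-butyl (2Z,4S)-2-iodo-4-methylhex-2-enoate, via (S)-2-methylbutanal 8 (not isolated)
Conditions: (COCl)2, DMSO, CH2Cl2, −78 °C; iPr2NEt, −78 °C; then 6 (1.3 equiv), −78 °C → rt
Reagents that add atoms: none
Why: Swern oxidation and Wittig olefination in one flask, so the volatile, enolisable aldehyde 8 is consumed where it forms. The stabilised iodo ylide places the sec-butyl group trans to the ester and cis to iodine (2Z), which is the geometry of C4=C5 in the target; C3 comes unchanged from 7.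

Step 5
Reactants: 9 tert-butyl (2Z,4S)-2-iodo-4-methylhex-2-enoate; 10 (E)-1,2-bis(tributylstannyl)ethene
Product: 11 tert-butyl (2E,4S)-4-methyl-2-[(E)-2-(tributylstannyl)ethenyl]hex-2-enoate
Conditions: Pd2(dba)3 (2.5 mol %), AsPh3 (20 mol %), 10 (2.5 equiv), NMP, rt → 40 °C
Reagents that add atoms: none
Why: Stille coupling; the α-iodoenoate adds quickly to zerovalent palladium and both sp2 carbons react with retention. The excess of 10 holds the reaction at the mono-coupling stage.

Step 6
Reactants: 11 tert-butyl (2E,4S)-4-methyl-2-[(E)-2-(tributylstannyl)ethenyl]hex-2-enoate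
Product: 12 tert-butyl (2E,4S)-2-[(E)-2-bromoethenyl]-4-methylhex-2-enoate
Conditions: NBS, MeCN, 0 °C, dark
Reagents that add atoms: N-bromosuccinimide, O=C1CCC(=O)N1Br
Why: Ipso bromodestannylation of an alkenylstannane proceeds with retention; the C–Sn bond is by far the most nucleophilic site of the electron-poor diene.

Step 7
Reactants: 4 1-(1,3-dioxoisoindolin-2-yl) 6-methyl (3R)-3-methylhexanedioate; 12 tert-butyl (2E,4S)-2-[(E)-2-bromoethenyl]-4-methylhex-2-enoate
Product: 13 methyl (4R,6E,8E,10S)-8-(tert-butoxycarbonyl)-4,10-dimethyldodeca-6,8-dienoate
Conditions: NiCl2·6H2O (20 mol %), 2,2'-bipyridine (20 mol %), AgNO3 (0.3 equiv), LiCl, DMF, undivided cell, Mg anode, reticulated vitreous carbon cathode, constant current (about 2.5 F/mol), rt; 4 (1.5 equiv)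
Reagents that add atoms: none
Why: This is a nickel-electrocatalytic decarboxylative alkenylation of a redox-active ester with an alkenyl halide, a known reaction type for primary alkyl N-acyloxyphthalimides. Cathodic reduction of the bipyridine complex of NiCl2 (divalent nickel) gives low-valent nickel, which inserts into the C7–Br bond of 12 with retention of the E geometry. One-electron reduction of 4, by low-valent nickel or at the silver-coated cathode, releases phthalimide anion, CO2 and the primary C8 radical. The alkenylnickel species captures this radical (divalent nickel going to trivalent nickel), and reductive elimination forms C7–C8 while the magnesium anode supplies the electrons. No ring is closed and no stereocentre is formed: C9 is β to the radical centre and C3 is beyond the diene, so both are carried through unchanged. The step needs the C8 radical to be captured by nickel rather than to add to the dienoate, dimerise or be reduced; capture is fast, the electrophilic C4 of 12 is shielded by the sec-butyl group, and 4 is used in excess. The E geometry at C6=C7 is secured because oxidative addition and reductive elimination at an sp2 carbon are stereoretentive, and no base or carbon nucleophile is present to disturb the two esters or H–C3.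

Step 8
Reactants: 13 methyl (4R,6E,8E,10S)-8-(tert-butoxycarbonyl)-4,10-dimethyldodeca-6,8-dienoate
Product: 14 (4R,6E,8E,10S)-8-(tert-butoxycarbonyl)-4,10-dimethyldodeca-6,8-dienoic acid
Conditions: LiOH·H2O (1.5 equiv), THF/H2O (3:1), 0 °C → rt; then cold aq. HCl to pH 3–4
Reagents that add atoms: lithium hydroxide, [Li+].[OH-]
Why: Saponification of the unhindered methyl ester; the tert-butyl ester of the hindered, conjugated acid resists hydroxide, and aqueous hydroxide at room temperature should not remove H–C3.

Step 9
Reactants: 14 (4R,6E,8E,10S)-8-(tert-butoxycarbonyl)-4,10-dimethyldodeca-6,8-dienoic acid; 15 Meldrum's acid (2,2-dimethyl-1,3-dioxane-4,6-dione)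
Product: 16 tert-butyl (2E,4S)-2-[(1E,4R)-7-(2,2-dimethyl-4,6-dioxo-1,3-dioxan-5-ylidene)-7-hydroxy-4-methylhept-1-en-1-yl]-4-methylhex-2-enoate
Conditions: DCC, DMAP, CH2Cl2, 0 °C → rt; cold aq. KHSO4 wash, used crude
Reagents that add atoms: none
Why: C-Acylation of Meldrum's acid by the carbodiimide-activated acid with DMAP as acyl transfer agent gives the enolised acyl Meldrum's acid; the acid has no α-stereocentre.

Step 10
Reactants: 16 tert-butyl (2E,4S)-2-[(1E,4R)-7-(2,2-dimethyl-4,6-dioxo-1,3-dioxan-5-ylidene)-7-hydroxy-4-methylhept-1-en-1-yl]-4-methylhex-2-enoate; 17 methyl (R)-3-hydroxybutanoate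
Product: 19 methyl (3R)-3-{[(6R,8E,10E,12S)-10-(tert-butoxycarbonyl)-6,12-dimethyl-3-oxotetradeca-8,10-dienoyl]oxy}butanoate, via acylketene 18 (not isolated)
Conditions: 17 (1.5 equiv), toluene, 90 °C
Reagents that add atoms: none
Why: Thermal cycloreversion of the acyl Meldrum's acid releases acetone, CO2 and an acylketene, which the secondary alcohol traps under neutral conditions to give the β-keto ester. The C–O bond of 17 is not broken, so C6' keeps its R configuration.

Step 11
Reactants: 19 methyl (3R)-3-{[(6R,8E,10E,12S)-10-(tert-butoxycarbonyl)-6,12-dimethyl-3-oxotetradeca-8,10-dienoyl]oxy}butanoate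
Product: 20 tert-butyl (2E,4S)-2-[(1E,4R)-7-[(6R)-4-hydroxy-6-methyl-2-oxo-5,6-dihydro-2H-pyran-3-yl]-4-methyl-7-oxohept-1-en-1-yl]-4-methylhex-2-enoate
Conditions: KOtBu (1.1 equiv), THF/tBuOH, 0 °C → rt; then cold aq. HCl to pH 2–3
Reagents that add atoms: none
Why: Dieckmann condensation: the β-keto ester enolate attacks the methyl ester to close the six-membered ring (C3'–C4'), and the acidic tricarbonyl product is deprotonated at once. With about one equivalent of base the medium is never strongly basic, which protects H–C3 and suppresses elimination of the C6' oxygen.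

Step 12
Reactants: 20 tert-butyl (2E,4S)-2-[(1E,4R)-7-[(6R)-4-hydroxy-6-methyl-2-oxo-5,6-dihydro-2H-pyran-3-yl]-4-methyl-7-oxohept-1-en-1-yl]-4-methylhex-2-enoate
Product: 21 (2E,4S)-2-[(1E,4R)-7-[(6R)-4-hydroxy-6-methyl-2-oxo-5,6-dihydro-2H-pyran-3-yl]-4-methyl-7-oxohept-1-en-1-yl]-4-methylhex-2-enoic acid (target)
Conditions: TFA/CH2Cl2 (1:4), 0 °C → rt
Reagents that add atoms: none
Why: Acidolysis of the tert-butyl ester by loss of the tert-butyl cation; the electron-poor diene, the acylpyranone and the three stereocentres have no acid-labile bond under these conditions.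

## Compound list

1 | (R)-citronellic acid, (3R)-3,7-dimethyloct-6-enoic acid | OC(=O)C[C@H](C)CCC=C(C)C | starting material
2 | (3R)-3-methyl-6-oxohexanoic acid (sodium salt in the flask) | OC(=O)C[C@H](C)CCC=O | intermediate
3 | (3R)-6-methoxy-3-methyl-6-oxohexanoic acid | COC(=O)CC[C@@H](C)CC(=O)O | intermediate
4 | 1-(1,3-dioxoisoindolin-2-yl) 6-methyl (3R)-3-methylhexanedioate | COC(=O)CC[C@@H](C)CC(=O)ON1C(=O)c2ccccc2C1=O | intermediate
5 | tert-butyl 2-(triphenylphosphoranylidene)acetate | CC(C)(C)OC(=O)C=P(c1ccccc1)(c1ccccc1)c1ccccc1 | starting material
6 | tert-butyl 2-iodo-2-(triphenylphosphoranylidene)acetate | CC(C)(C)OC(=O)C(I)=P(c1ccccc1)(c1ccccc1)c1ccccc1 | intermediate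
7 | (S)-2-methylbutan-1-ol | CC[C@H](C)CO | starting material
8 | (S)-2-methylbutanal | CC[C@H](C)C=O | intermediate
9 | tert-butyl (2Z,4S)-2-iodo-4-methylhex-2-enoate | CC[C@H](C)/C=C(\I)C(=O)OC(C)(C)C | intermediate
10 | (E)-1,2-bis(tributylstannyl)ethene | CCCC[Sn](CCCC)(CCCC)/C=C/[Sn](CCCC)(CCCC)CCCC | starting material
11 | tert-butyl (2E,4S)-4-methyl-2-[(E)-2-(tributylstannyl)ethenyl]hex-2-enoate | CC[C@H](C)/C=C(\C=C\[Sn](CCCC)(CCCC)CCCC)C(=O)OC(C)(C)C | intermediate
12 | tert-butyl (2E,4S)-2-[(E)-2-bromoethenyl]-4-methylhex-2-enoate | CC[C@H](C)/C=C(\C=C\Br)C(=O)OC(C)(C)C | intermediate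
13 | methyl (4R,6E,8E,10S)-8-(tert-butoxycarbonyl)-4,10-dimethyldodeca-6,8-dienoate | CC[C@H](C)/C=C(\C=C\C[C@H](C)CCC(=O)OC)C(=O)OC(C)(C)C | intermediate
14 | (4R,6E,8E,10S)-8-(tert-butoxycarbonyl)-4,10-dimethyldodeca-6,8-dienoic acid | CC[C@H](C)/C=C(\C=C\C[C@H](C)CCC(=O)O)C(=O)OC(C)(C)C | intermediate
15 | Meldrum's acid, 2,2-dimethyl-1,3-dioxane-4,6-dione | CC1(C)OC(=O)CC(=O)O1 | starting material
16 | tert-butyl (2E,4S)-2-[(1E,4R)-7-(2,2-dimethyl-4,6-dioxo-1,3-dioxan-5-ylidene)-7-hydroxy-4-methylhept-1-en-1-yl]-4-methylhex-2-enoate | CC[C@H](C)/C=C(\C=C\C[C@H](C)CCC(O)=C1C(=O)OC(C)(C)OC1=O)C(=O)OC(C)(C)C | intermediate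
17 | methyl (R)-3-hydroxybutanoate | COC(=O)C[C@@H](C)O | starting material
18 | acylketene, tert-butyl (2E,4S)-4-methyl-2-[(1E,4R)-4-methyl-7,9-dioxonona-1,8-dien-1-yl]hex-2-enoate | CC[C@H](C)/C=C(\C=C\C[C@H](C)CCC(=O)C=C=O)C(=O)OC(C)(C)C | intermediate
19 | methyl (3R)-3-{[(6R,8E,10E,12S)-10-(tert-butoxycarbonyl)-6,12-dimethyl-3-oxotetradeca-8,10-dienoyl]oxy}butanoate | CC[C@H](C)/C=C(\C=C\C[C@H](C)CCC(=O)CC(=O)O[C@H](C)CC(=O)OC)C(=O)OC(C)(C)C | intermediate
20 | tert-butyl (2E,4S)-2-[(1E,4R)-7-[(6R)-4-hydroxy-6-methyl-2-oxo-5,6-dihydro-2H-pyran-3-yl]-4-methyl-7-oxohept-1-en-1-yl]-4-methylhex-2-enoate | CC[C@H](C)/C=C(\C=C\C[C@H](C)CCC(=O)C1=C(O)C[C@@H](C)OC1=O)C(=O)OC(C)(C)C | intermediate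
21 | (2E,4S)-2-[(1E,4R)-7-[(6R)-4-hydroxy-6-methyl-2-oxo-5,6-dihydro-2H-pyran-3-yl]-4-methyl-7-oxohept-1-en-1-yl]-4-methylhex-2-enoic acid | CC[C@H](C)/C=C(\C=C\C[C@H](C)CCC(=O)C1=C(O)C[C@@H](C)OC1=O)C(=O)O | target

## Step count and least certain steps

Total: 12 steps. Longest linear sequence: 10 steps (steps 3 to 12, from ylide 5); the redox-active ester branch is 2 steps (steps 1 and 2) before the union.

**Step 7 (key step).** The most likely failure is loss of the C8 radical before nickel captures it, by hydrogen abstraction, dimerisation or addition to the dienoate of 12. This would be compounded by slow oxidative addition of the alkenyl bromide, or by cathodic reduction of the diene.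

Fallback, from acid 3 back to 13: photochemical iododecarboxylation with (diacetoxyiodo)benzene and iodine (a Hunsdiecker-type reaction) converts 3 into methyl (4R)-5-iodo-4-methylpentanoate F1. Zinc insertion (Zn dust, LiCl, THF) gives [(2R)-5-methoxy-2-methyl-5-oxopentyl]zinc iodide F2. Negishi coupling of F2 with bromide 12 under Pd(PPh3)4 in THF forms the same C7–C8 bond by a two-electron pathway and returns to 13.

**Step 11.** The most likely failure is E1cB elimination across C5'–C6' (deprotonation α to the methyl ester and expulsion of the β-keto carboxylate) in competition with ring closure. With excess base there could also be vinylogous deprotonation at C3.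

Fallback, from acid 14 back to 20, bypassing steps 9 to 11: the ring is made first and acylated afterwards. Ester 17 undergoes a crossed Claisen condensation with the lithium enolate of tert-butyl acetate (excess, THF, −78 to −20 °C) to give tert-butyl (5R)-5-hydroxy-3-oxohexanoate F3. TFA in CH2Cl2 cleaves and lactonises F3 to (6R)-4-hydroxy-6-methyl-5,6-dihydro-2H-pyran-2-one F4. Acid 14 and F4 with DCC and DMAP in CH2Cl2 give the enol ester (6R)-6-methyl-2-oxo-5,6-dihydro-2H-pyran-4-yl (4R,6E,8E,10S)-8-(tert-butoxycarbonyl)-4,10-dimethyldodeca-6,8-dienoate F5. DMAP then promotes the Fries-type O-to-C acyl shift of F5 to C3', which gives 20.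

**Step 4.** The most likely failures are partial enolisation of aldehyde 8 before the rather unreactive iodo ylide consumes it (erosion of C3), and incomplete Z selectivity of the iodo-olefination.

Fallback, from alcohol 7 back to 11: the same one-flask Swern oxidation is followed by Wittig reaction with the more reactive parent ylide 5, giving tert-butyl (2E,4S)-4-methylhex-2-enoate F6. Bromine in CH2Cl2 adds anti to give tert-butyl (4S)-2,3-dibromo-4-methylhexanoate F7, which is not isolated. Et3N eliminates HBr from F7 through the ester enolate, which should favour tert-butyl (2Z,4S)-2-bromo-4-methylhex-2-enoate F8. Stille coupling of F8 with 10 under the conditions of step 5 returns to 11.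

**Step 5.** The most likely failures are coupling at both tin termini of 10, and protodestannylation of the dienylstannane during isolation.

Fallback, from iodide 9 back to 12, bypassing 11 and step 6: Stille coupling of 9 with ethynyltributylstannane (Pd(PPh3)4, CuI, DMF) gives tert-butyl (2E,4S)-2-ethynyl-4-methylhex-2-enoate F9. Hydrozirconation with Cp2Zr(H)Cl in THF gives the alkenylzirconium compound tert-butyl (2E,4S)-2-{(E)-2-[chlorobis(cyclopentadienyl)zirconio]ethenyl}-4-methylhex-2-enoate F10, which is brominated in the same flask with NBS to give 12.

**Step 1.** The most likely failures are incomplete oxidation of the aldehyde stage when the substrate is present as a poorly soluble sodium carboxylate, and saponification of the new methyl ester during the alkaline work-up, which would erase the difference between the two termini.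

Fallback, from acid 1 back to 3: esterification with Boc2O, DMAP and tBuOH gives tert-butyl (3R)-3,7-dimethyloct-6-enoate F11. Ozonolysis of this neutral substrate in methanolic NaOH gives 1-tert-butyl 6-methyl (3R)-3-methylhexanedioate F12. TFA in CH2Cl2 removes the tert-butyl group of F12 and returns to 3.

## Further compounds

F1 | step 7 | methyl (4R)-5-iodo-4-methylpentanoate | COC(=O)CC[C@@H](C)CI
F2 | step 7 | [(2R)-5-methoxy-2-methyl-5-oxopentyl]zinc iodide | COC(=O)CC[C@@H](C)C[Zn]I
F3 | step 11 | tert-butyl (5R)-5-hydroxy-3-oxohexanoate | C[C@@H](O)CC(=O)CC(=O)OC(C)(C)C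
F4 | step 11 | (6R)-4-hydroxy-6-methyl-5,6-dihydro-2H-pyran-2-one | C[C@@H]1CC(O)=CC(=O)O1
F5 | step 11 | (6R)-6-methyl-2-oxo-5,6-dihydro-2H-pyran-4-yl (4R,6E,8E,10S)-8-(tert-butoxycarbonyl)-4,10-dimethyldodeca-6,8-dienoate | CC[C@H](C)/C=C(\C=C\C[C@H](C)CCC(=O)OC1=CC(=O)O[C@H](C)C1)C(=O)OC(C)(C)C
F6 | step 4 | tert-butyl (2E,4S)-4-methylhex-2-enoate | CC[C@H](C)/C=C/C(=O)OC(C)(C)C
F7 | step 4 | tert-butyl (4S)-2,3-dibromo-4-methylhexanoate (anti adduct, two diastereomers at C2 and C3) | CC[C@H](C)C(Br)C(Br)C(=O)OC(C)(C)C
F8 | step 4 | tert-butyl (2Z,4S)-2-bromo-4-methylhex-2-enoate | CC[C@H](C)/C=C(\Br)C(=O)OC(C)(C)C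
F9 | step 5 | tert-butyl (2E,4S)-2-ethynyl-4-methylhex-2-enoate | CC[C@H](C)/C=C(\C#C)C(=O)OC(C)(C)C
F10 | step 5 | tert-butyl (2E,4S)-2-{(E)-2-[chlorobis(cyclopentadienyl)zirconio]ethenyl}-4-methylhex-2-enoate | CC[C@H](C)/C=C(\C=C\[Zr](Cl)(C1C=CC=C1)C1C=CC=C1)C(=O)OC(C)(C)C
F11 | step 1 | tert-butyl (3R)-3,7-dimethyloct-6-enoate | CC(C)=CCC[C@@H](C)CC(=O)OC(C)(C)C
F12 | step 1 | 1-tert-butyl 6-methyl (3R)-3-methylhexanedioate | COC(=O)CC[C@@H](C)CC(=O)OC(C)(C)C
A1 | alternative 1 | 4-methylcyclohexanone | CC1CCC(=O)CC1
A2 | alternative 1 | (R)-5-methyloxepan-2-one | C[C@@H]1CCC(=O)OCC1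
A3 | alternative 1 | methyl (4R)-4-methyl-6-oxohexanoate | COC(=O)CC[C@@H](C)CC=O
A4 | alternative 2 | (6R)-3-acetyl-4-hydroxy-6-methyl-5,6-dihydro-2H-pyran-2-one | CC(=O)C1=C(O)C[C@@H](C)OC1=O
A5 | alternative 2 | tert-butyl (2E,4S)-2-[(1E,4S)-5-iodo-4-methylpent-1-en-1-yl]-4-methylhex-2-enoate | CC[C@H](C)/C=C(\C=C\C[C@H](C)CI)C(=O)OC(C)(C)C
A6 | alternative 2 | tert-butyl (2E,4S)-2-[(1E,4R)-7-[(6R)-4-hydroxy-6-methyl-2-oxo-5,6-dihydro-2H-pyran-3-yl]-4-methyl-7-oxohept-1-en-1-yl]-4-methylhex-2-enoate (identical with 20) | CC[C@H](C)/C=C(\C=C\C[C@H](C)CCC(=O)C1=C(O)C[C@@H](C)OC1=O)C(=O)OC(C)(C)C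
A7 | alternative 3 | tert-butyl (2E,4S)-4-methyl-2-[(1S)-1-(propanoyloxy)prop-2-en-1-yl]hex-2-enoate | CC[C@H](C)/C=C(\[C@@H](OC(=O)CC)C=C)C(=O)OC(C)(C)C
A8 | alternative 3 | (2S,4E,6E,8S)-6-(tert-butoxycarbonyl)-2,8-dimethyldeca-4,6-dienoic acid | CC[C@H](C)/C=C(\C=C\C[C@H](C)C(=O)O)C(=O)OC(C)(C)C
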